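Assumption: the indolinol 13 is made and carried on as the racemate, because its only stereocentre (C3) is lost in step 7; its SMILES shows one enantiomer.

## Analysis of the target

The target 17 is a 1H-indole, a benzene ring fused to a pyrrole ring through the C3a–C7a bond. It carries bromine on C2 and C3 of the pyrrole ring and on C4 and C7 of the benzene ring; only N1, C5 and C6 keep their hydrogens. The target has no stereocentre. The one stereocentre met on the way, C3 of the indolinol 13, is formed as a racemate and disappears on aromatisation.

The sensitive part is the N–H 2,3-dibromoindole unit, an electron-rich halo-enamine that is prone to oxidation to oxindoles and to decomposition by acid and light. It should therefore be made last and under neutral conditions. Once C–Br bonds are present, zerovalent palladium, alkyllithium reagents, dissolving metals and hydrogenation are excluded.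

The real difficulty lies in the benzene ring. An indole is brominated at C3, then C2, then C5 or C6, and not cleanly at C4 and C7, so these two bromines must arrive together with the six-membered ring. The strategy rests on one feature: the ring-fusion atoms C3a and C7a are neighbours and each has a brominated neighbour (C4 beside C3a, C7 beside C7a). Read as the two ends of a triple bond, they define 3,6-dibromobenzyne 11, which has a mirror plane through that bond. N1 and C3 can then be attached to it without any question of orientation.

## Retrosynthetic reasoning

**C2–Br and C3–Br (17 to 15).** These two bonds are cut first because C3 and C2 are the innately nucleophilic positions of an indole. The forward reaction is a double electrophilic bromination of 4,7-dibromo-1H-indole 15, placed at the very end so that the labile 2,3-dibromoindole is never carried through other steps. The benzene ring of 15 is deactivated by its two bromines and should stay untouched.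

**N–H and the C2=C3 double bond (15 to 14 to 13).** The N–H of 15 is traced back to the N-sulfonylindole 14, and the C2=C3 double bond of 14 to the C3 carbinol of the indolinol 13 by dehydration. The sulfonyl group is needed in the ring-forming step, where it makes nitrogen acidic and nucleophilic as its anion. Hydroxide removes it from an indole easily. Writing C3 as a carbinol carbon reveals it as a former aldehyde carbon.

**N1–C7a and C3–C3a (13 to 11 and 10).** Both bonds that join the five-membered ring to the benzene ring are cut in one operation. This leaves the aryne 11 and the two-carbon fragment 4-methyl-N-(2-oxoethyl)benzenesulfonamide 10, whose nitrogen is a nucleophile and whose aldehyde carbon is an electrophile. That polarity matches an aryne, which first accepts a nucleophile and then, as the aryl anion, attacks an electrophile. Cutting elsewhere (N1–C2 or C2–C3) would require a tetrasubstituted benzene with two different ortho substituents between the bromines, which is much harder to reach. The forward reaction must release 11 under conditions that 10 tolerates, so 11 is traced to the ortho-silylaryl triflate 6, which forms the aryne with fluoride at room temperature.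

**C–Si and O–S of the aryne precursor (6 to 5 to 2 to 1).** The triflate 6 comes from the silylphenol 5. The C–Si bond of 5 is traced to the silyl ether 2 of 2,5-dibromophenol 1, in which both bromines already stand para to each other. The carbon that must carry silicon is the only one flanked by oxygen and bromine. It can be deprotonated with an amide base, and the silyl group then moves from oxygen to carbon. No C–Br bond is made or broken in this branch.

**N–S and the aldehyde (10 to 9 to 7 and 8).** The aldehyde 10 is traced to its dimethyl acetal 9, and 9 to aminoacetaldehyde dimethyl acetal 7 and p-toluenesulfonyl chloride 8. The acetal protects the carbonyl during sulfonylation, and the sensitive free aldehyde is released only just before the key step.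

## Alternatives that were turned down

**Alternative 1:** The benzene ring is cut at C3a–C4 and C7–C7a. C4–C7 with both bromines come from 2,5-dibromothiophene 1,1-dioxide A1, and C3a, C7a and the rest of the five-membered ring come from tert-butyl 2,3-dihydropyrrole-1-carboxylate A2.
- Forward key step: an inverse-demand [4+2] cycloaddition of the electron-poor diene A1 with the electron-rich enecarbamate A2, followed by cheletropic extrusion of the sulfonyl bridge, should give the cis-fused diene tert-butyl cis-4,7-dibromo-2,3,3a,7a-tetrahydroindole-1-carboxylate A3 (racemic).
- For it: the bromines sit on C4 and C7 by construction, the electronic pairing is good, and no metal is needed. On certainty of the bromine positions it equals the chosen route.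
- Against it: A3 is four hydrogens away from an indole, so two dehydrogenations must follow. The first is endangered because the C7a–N bond of A3 is allylic and β to the C3a hydrogen, so aromatisation by β-elimination of the carbamate nitrogen, which opens the five-membered ring, competes with loss of hydrogen. A1 must be made by oxidising the parent thiophene and dimerises readily, and A3 is itself a diene that can react further.
- Comparison: after the oxidations come carbamate removal and the double bromination, so the sequence is no shorter. The chosen route forms the benzene ring already aromatic and reaches the indole by a dehydration and not by oxidations.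

**Alternative 2:** C5–C6 and both C–Br bonds at C4 and C7 are cut together, which leads to 2,3-diethynyl-1-(4-methylphenylsulfonyl)pyrrole A4.
- Forward key step: heating A4 in bromotrichloromethane A5 should cause Bergman cycloaromatisation to the 4,7-diradical of the N-sulfonylindole. Each radical centre takes a bromine atom from A5 to give 4,7-dibromo-1-(4-methylphenylsulfonyl)indole A6, the same compound as 14.
- For it: the ring and both difficult bromines are made in one step, at exactly the carbons that electrophilic bromination cannot reach, and the product lies one step beyond the product of the chosen key step. In bond-forming economy of the key step this alternative is stronger.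
- Against it: an enediyne whose double bond belongs to a five-membered ring holds the alkyne termini further apart than a six-membered one does, so cyclisation needs temperatures at which terminal diynes polymerise. The diradical abstracts hydrogen (from the tolyl methyl group or from A4) about as readily as bromine, so mixtures of di-, mono- and non-brominated indoles are to be expected. The trichloromethyl radicals left behind can add to the alkynes of A4 and start chains. A4 itself needs a 2,3-dihalogenated N-sulfonylpyrrole, two Sonogashira couplings and a desilylation, so the saving at the key step is spent beforehand.
- Comparison: the chosen route uses closed-shell polar steps at room temperature, whose outcome is fixed by the structures of 6 and 10 and not by relative rates of radical abstraction.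

**Alternative 3:** Only N1–C7a is cut. This leads to ethyl (Z)-2-azido-3-(2,5-dibromophenyl)acrylate A9, made by Knoevenagel condensation of 2,5-dibromobenzaldehyde A7 with ethyl azidoacetate A8.
- Forward key step (Hemetsberger–Knittel indole synthesis): thermolysis of A9 causes denitrogenation, and the vinyl nitrene, in equilibrium with its 2H-azirine, bonds to the only free ortho carbon to give ethyl 4,7-dibromo-1H-indole-2-carboxylate A10.
- For it: the reaction type is well established for halogenated benzaldehydes, the orientation is fixed because the other ortho position carries bromine, and the bicyclic core is reached in two steps from simple materials. In precedent and in length (about five steps to 17) this alternative is stronger than the chosen route.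
- Against it: A10 carries at C2 a carbon that the target lacks. The ester must be hydrolysed and the acid decarboxylated before 15 is reached, normally with copper near 200 °C, where aryl C–Br bonds are liable to reduction and coupling. The condensation to A9 tends to be inefficient with ortho-substituted, electron-poor aldehydes, and A8 and A9 are energetic azides that must be heated.
- Comparison: the chosen route offers instead a pyrrole ring formed with C2 and C3 unsubstituted, so nothing has to be removed at high temperature next to aryl bromides. It also runs azide-free at room temperature and assembles the core convergently from two easily made fragments.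

Key step: step 6

## Route

Step 1
Reactants: 1 2,5-dibromophenol
Product: 2 (2,5-dibromophenoxy)trimethylsilane
Conditions: (Me3Si)2NH (0.6 equiv), THF, 65 °C; volatiles removed in vacuo, crude used
Reagents that add atoms: hexamethyldisilazane, C[Si](C)(C)N[Si](C)(C)C
Why: O-Silylation of an acidic phenol by a silazane, driven by loss of the volatile amine by-product; no salts form, so the moisture-sensitive aryl silyl ether can be used directly.

Step 2
Reactants: 2 (2,5-dibromophenoxy)trimethylsilane
Product: 5 3,6-dibromo-2-(trimethylsilyl)phenol, via (3,6-dibromo-2-lithiophenoxy)trimethylsilane 3 (not isolated), via lithium 3,6-dibromo-2-(trimethylsilyl)phenoxide 4 (not isolated)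
Conditions: LiN(iPr)2 (1.1 equiv, commercial solution), THF, −78 °C; then AcOH, −78 °C to rt
Reagents that add atoms: none
Why: Directed ortho-lithiation followed by retro-Brook rearrangement (anionic 1,3 O-to-C silyl shift): C6–H is the only ring proton acidified by both the oxygen and a bromine, and the amide base deprotonates without exchanging C–Br. The neighbouring O–Si group should capture the aryllithium 3 intramolecularly before it can lose LiBr, and the strong O–Li bond of 4 drives the shift.

Step 3
Reactants: 5 3,6-dibromo-2-(trimethylsilyl)phenol
Product: 6 3,6-dibromo-2-(trimethylsilyl)phenyl trifluoromethanesulfonate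
Conditions: Tf2O (1.2 equiv), pyridine (2 equiv), CH2Cl2, 0 °C
Reagents that add atoms: trifluoromethanesulfonic anhydride, O=S(=O)(C(F)(F)F)OS(=O)(=O)C(F)(F)F
Why: O-Triflation of a phenol; the ortho bromine acidifies the phenol, which should react at oxygen despite its two ortho substituents, and the aryl–Si bond is inert to Tf2O and pyridine.

Step 4
Reactants: 7 aminoacetaldehyde dimethyl acetal (2,2-dimethoxyethanamine); 8 p-toluenesulfonyl chloride
Product: 9 N-(2,2-dimethoxyethyl)-4-methylbenzenesulfonamide
Conditions: Et3N (1.5 equiv), CH2Cl2, 0 °C to rt
Reagents that add atoms: none
Why: Sulfonamide formation from a primary amine and a sulfonyl chloride; the acetal is stable to the basic medium.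

Step 5
Reactants: 9 N-(2,2-dimethoxyethyl)-4-methylbenzenesulfonamide
Product: 10 4-methyl-N-(2-oxoethyl)benzenesulfonamide
Conditions: 1 M aq HCl, THF, 40 °C; extracted, dried and used at once
Reagents that add atoms: water, O
Why: Acid-catalysed hydrolysis of a dimethyl acetal; the sulfonamide is inert to dilute acid, and the aldehyde is taken on without storage because α-heteroatom aldehydes hydrate and oligomerise on standing.

Step 6
Reactants: 6 3,6-dibromo-2-(trimethylsilyl)phenyl trifluoromethanesulfonate; 10 4-methyl-N-(2-oxoethyl)benzenesulfonamide
Product: 13 rac-4,7-dibromo-1-(4-methylphenylsulfonyl)indolin-3-ol, via 3,6-dibromobenzyne 11 (not isolated), via caesium 3,6-dibromo-2-[(2-oxoethyl)(4-methylphenylsulfonyl)amino]benzenide 12 (not isolated)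
Conditions: CsF (3 equiv), 10 (1.5 equiv), MeCN, 25 °C, 6 added slowly
Reagents that add atoms: none
Why: Fluoride attacks the silicon of 6 and the developing aryl anion expels triflate, a far better leaving group than the bromide on its other side, to give the aryne 11. The sulfonamide of 10, deprotonated by fluoride, adds through nitrogen to one end of the strained triple bond (N1–C7a); the two ends are equivalent by the mirror plane of 11, so only one aryl anion 12 can form, and the adjacent C–Br stabilises it inductively. Anion 12 then adds to the aldehyde held two atoms away on nitrogen in a 5-exo-trig closure (C3–C3a), and protonation of the alkoxide gives 13. The closest known reaction type is the fluoride-induced annulation of arynes with N-sulfonyl α-amino ketones to 3-hydroxyindolines; an aldehyde is a better acceptor than a ketone and the two bromines lower the aryne LUMO, so both changes should help. The new stereocentre C3 is formed without control, because the aldehyde faces are enantiotopic in an achiral substrate, and the racemate is acceptable since C3 becomes sp2 in step 7. The selectivity needed is chemoselectivity of 12: ring closure must outrun protonation (by MeCN, by N–H or by its own α-CH2) and loss of bromide to a second aryne, which the intramolecular five-membered closure onto an aldehyde should secure. Slow release of 11 by sparingly soluble CsF and the excess of 10 keep the aryne concentration low and so suppress arylation of the product alkoxide.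

Step 7
Reactants: 13 rac-4,7-dibromo-1-(4-methylphenylsulfonyl)indolin-3-ol
Product: 14 4,7-dibromo-1-(4-methylphenylsulfonyl)indole
Conditions: TsOH·H2O (10 mol %), toluene, 90 °C
Reagents that add atoms: none
Why: Acid-catalysed dehydration (E1 through the benzylic C3 cation, then loss of a C2 proton), driven by formation of the aromatic pyrrole ring; the sulfonamide and the aryl bromides are stable to catalytic sulfonic acid.

Step 8
Reactants: 14 4,7-dibromo-1-(4-methylphenylsulfonyl)indole
Product: 15 4,7-dibromo-1H-indole
Conditions: KOH (5 equiv), THF/MeOH/H2O, 65 °C
Reagents that add atoms: none
Why: Nucleophilic cleavage of the N–S bond of an N-sulfonylindole, in which the indolide is a good leaving group; relief of the clash between the sulfonyl group and the C7 bromine should help. The unactivated aryl bromides do not undergo substitution under these conditions.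

Step 9
Reactants: 15 4,7-dibromo-1H-indole
Product: 17 2,3,4,7-tetrabromo-1H-indole, via 3,4,7-tribromo-1H-indole 16 (not isolated)
Conditions: NBS (2.1 equiv), dry DMF, 0 °C to rt, dark
Reagents that add atoms: N-bromosuccinimide, O=C1CCC(=O)N1Br
Why: Electrophilic bromination of an indole: the first equivalent reacts at C3, the most nucleophilic position, to give 16, and the second brominates the 3-bromoindole at C2 (attack at C3 to a 3,3-dibromoindolenine with 1,2-shift of bromine, or direct attack at C2). The benzene ring, deactivated by two bromines, should be left alone, and exclusion of water and light guards against oxindole formation.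

## Compound list

1 | 2,5-dibromophenol | Oc1cc(Br)ccc1Br | starting material
2 | (2,5-dibromophenoxy)trimethylsilane | C[Si](C)(C)Oc1cc(Br)ccc1Br | intermediate
3 | (3,6-dibromo-2-lithiophenoxy)trimethylsilane | C[Si](C)(C)Oc1c([Li])c(Br)ccc1Br | intermediate
4 | lithium 3,6-dibromo-2-(trimethylsilyl)phenoxide | [Li+].[O-]c1c(Br)ccc(Br)c1[Si](C)(C)C | intermediate
5 | 3,6-dibromo-2-(trimethylsilyl)phenol | Oc1c(Br)ccc(Br)c1[Si](C)(C)C | intermediate
6 | 3,6-dibromo-2-(trimethylsilyl)phenyl trifluoromethanesulfonate | C[Si](C)(C)c1c(Br)ccc(Br)c1OS(=O)(=O)C(F)(F)F | intermediate
7 | aminoacetaldehyde dimethyl acetal (2,2-dimethoxyethanamine) | COC(CN)OC | starting material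
8 | p-toluenesulfonyl chloride | Cc1ccc(cc1)S(Cl)(=O)=O | starting material
9 | N-(2,2-dimethoxyethyl)-4-methylbenzenesulfonamide | COC(CNS(=O)(=O)c1ccc(C)cc1)OC | intermediate
10 | 4-methyl-N-(2-oxoethyl)benzenesulfonamide | Cc1ccc(cc1)S(=O)(=O)NCC=O | intermediate
11 | 3,6-dibromobenzyne (3,6-dibromo-1,2-didehydrobenzene) | BrC1=CC=C(Br)C#C1 | intermediate
12 | caesium 3,6-dibromo-2-[(2-oxoethyl)(4-methylphenylsulfonyl)amino]benzenide | Cc1ccc(cc1)S(=O)(=O)N(CC=O)c1c(Br)ccc(Br)[c-]1.[Cs+] | intermediate
13 | rac-4,7-dibromo-1-(4-methylphenylsulfonyl)indolin-3-ol (one enantiomer drawn) | Cc1ccc(cc1)S(=O)(=O)N1C[C@@H](O)c2c(Br)ccc(Br)c12 | intermediate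
14 | 4,7-dibromo-1-(4-methylphenylsulfonyl)indole | Cc1ccc(cc1)S(=O)(=O)n1ccc2c(Br)ccc(Br)c12 | intermediate
15 | 4,7-dibromo-1H-indole | Brc1ccc(Br)c2[nH]ccc12 | intermediate
16 | 3,4,7-tribromo-1H-indole | Brc1c[nH]c2c(Br)ccc(Br)c12 | intermediate
17 | 2,3,4,7-tetrabromo-1H-indole | Brc1[nH]c2c(Br)ccc(Br)c2c1Br | target

## Step count and least certain steps

Total step count: 9. Longest linear sequence: 7 steps (steps 1, 2, 3, 6, 7, 8 and 9, from 1). The aldehyde branch (steps 4 and 5) joins at step 6.

**Step 6 (key step).** Three processes could divert it. The first is base-induced self-condensation of the enolisable aldehyde 10 before it is N-arylated. The second is premature protonation of the aryl anion 12 by solvent, by the N–H of a second molecule of 10, or by internal transfer from its own α-CH2, which would stop at an open-chain N-aryl sulfonamide. The third is loss of bromide from 12 to give a second aryne. The fallback replaces the aldehyde by an ester, which cannot self-condense under CsF. Glycine methyl ester hydrochloride and 8 (Et3N, CH2Cl2) would give methyl N-(4-methylphenylsulfonyl)glycinate F1. Treating 6 with F1 and CsF in MeCN should lead to N-arylation followed by intramolecular acylation of the aryl anion, as in aryne-based acridone and xanthone syntheses from ortho-heteroatom benzoates, here closing a five-membered ring to 4,7-dibromo-1-(4-methylphenylsulfonyl)indolin-3-one F2. Reduction of F2 with NaBH4 in MeOH at 0 °C would give the alcohol. This fallback sets out from 6 and 8 and returns to the route at 13.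

**Step 2.** The ortho-bromoaryllithium 3 may lose LiBr before the silyl group migrates, bromine may migrate between 3 and unreacted 2 (halogen dance), or the amide may attack silicon and strip the silyl group from oxygen. The fallback replaces migration by external trapping. Phenol 1 would be converted with MOMCl and iPr2NEt into 1,4-dibromo-2-(methoxymethoxy)benzene F3. LiN(iPr)2 would then be added at −78 °C to F3 in THF already containing Me3SiCl, so that the aryllithium is silylated as it forms, giving [3,6-dibromo-2-(methoxymethoxy)phenyl]trimethylsilane F4. HCl in MeOH at rt would remove the acetal. This fallback sets out from 1 and returns to the route at 5.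

**Step 9.** The second bromination may stall, since the C3-brominated intermediate 16 is deactivated and crowded by the C4 bromine. The indolenine stage may be diverted to oxindole-type products by traces of water, and the product may decompose on acidic supports or in light. The fallback installs the two bromines by different mechanisms. From 14, LiN(iPr)2 at −78 °C should lithiate C2 (directed by the sulfonyl group, without exchange of aryl bromides), and quenching with BrCCl2CCl2Br would give 2,4,7-tribromo-1-(4-methylphenylsulfonyl)indole F5. KOH as in step 8 would give 2,4,7-tribromo-1H-indole F6, and one equivalent of NBS would then brominate the remaining C3 position. This fallback sets out from 14 and returns to the route at 17.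

**Step 5.** Hydration, oligomerisation and self-aldol reaction of the α-sulfonamido aldehyde during aqueous acidic hydrolysis and concentration could erode the material, and the hydrolysis equilibrium may stay incomplete. The fallback reaches the aldehyde by oxidation under anhydrous, near-neutral conditions. Ethanolamine and 8 (Et3N, CH2Cl2, 0 °C, N-selective) would give N-(2-hydroxyethyl)-4-methylbenzenesulfonamide F7, and Dess–Martin periodinane in CH2Cl2 would oxidise it to the aldehyde. This fallback sets out from 8 and returns to the route at 10.

**Step 7.** Ionisation at C3 may be slow, because the cation is flanked by the C4 bromine and the ring nitrogen is sulfonylated, and forcing acid could then cause intermolecular etherification or oligomerisation in place of elimination. The fallback is a base-mediated elimination. Alcohol 13 would be converted with MsCl and Et3N in CH2Cl2 at 0 °C into rac-4,7-dibromo-1-(4-methylphenylsulfonyl)indolin-3-yl methanesulfonate F8. DBU at rt should then effect E2 loss of the sulfonate across C2–C3. This fallback sets out from 13 and returns to the route at 14.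

## Further compounds

F1 | step 6 | methyl N-(4-methylphenylsulfonyl)glycinate | COC(=O)CNS(=O)(=O)c1ccc(C)cc1
F2 | step 6 | 4,7-dibromo-1-(4-methylphenylsulfonyl)indolin-3-one | Cc1ccc(cc1)S(=O)(=O)N1CC(=O)c2c(Br)ccc(Br)c12
F3 | step 2 | 1,4-dibromo-2-(methoxymethoxy)benzene | COCOc1cc(Br)ccc1Br
F4 | step 2 | [3,6-dibromo-2-(methoxymethoxy)phenyl]trimethylsilane | COCOc1c(Br)ccc(Br)c1[Si](C)(C)C
F5 | step 9 | 2,4,7-tribromo-1-(4-methylphenylsulfonyl)indole | Cc1ccc(cc1)S(=O)(=O)n1c(Br)cc2c(Br)ccc(Br)c12
F6 | step 9 | 2,4,7-tribromo-1H-indole | Brc1cc2c(Br)ccc(Br)c2[nH]1
F7 | step 5 | N-(2-hydroxyethyl)-4-methylbenzenesulfonamide | Cc1ccc(cc1)S(=O)(=O)NCCO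
F8 | step 7 | rac-4,7-dibromo-1-(4-methylphenylsulfonyl)indolin-3-yl methanesulfonate (one enantiomer drawn) | Cc1ccc(cc1)S(=O)(=O)N1C[C@@H](OS(C)(=O)=O)c2c(Br)ccc(Br)c12
A1 | alternative 1 | 2,5-dibromothiophene 1,1-dioxide | O=S1(=O)C(Br)=CC=C1Br
A2 | alternative 1 | tert-butyl 2,3-dihydropyrrole-1-carboxylate | CC(C)(C)OC(=O)N1CCC=C1
A3 | alternative 1 | tert-butyl cis-4,7-dibromo-2,3,3a,7a-tetrahydroindole-1-carboxylate (racemic, one enantiomer drawn) | CC(C)(C)OC(=O)N1CC[C@@H]2C(Br)=CC=C(Br)[C@H]12
A4 | alternative 2 | 2,3-diethynyl-1-(4-methylphenylsulfonyl)pyrrole | Cc1ccc(cc1)S(=O)(=O)n1ccc(C#C)c1C#C
A5 | alternative 2 | bromotrichloromethane | BrC(Cl)(Cl)Cl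
A6 | alternative 2 | 4,7-dibromo-1-(4-methylphenylsulfonyl)indole | Cc1ccc(cc1)S(=O)(=O)n1ccc2c(Br)ccc(Br)c12
A7 | alternative 3 | 2,5-dibromobenzaldehyde | O=Cc1cc(Br)ccc1Br
A8 | alternative 3 | ethyl azidoacetate | CCOC(=O)CN=[N+]=[N-]
A9 | alternative 3 | ethyl (Z)-2-azido-3-(2,5-dibromophenyl)acrylate | CCOC(=O)/C(N=[N+]=[N-])=C/c1cc(Br)ccc1Br
A10 | alternative 3 | ethyl 4,7-dibromo-1H-indole-2-carboxylate | CCOC(=O)c1cc2c(Br)ccc(Br)c2[nH]1
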